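## Analysis of the target

The target is an achiral 2-arylbenzofuran. Benzo ring A (C3a, C4 to C7, C7a) is fused to furan ring B (O1, C2, C3), and C2 carries aryl ring C, a 3-hydroxy-4-methoxyphenyl group. C3 bears a methoxy group, so ring B is both an aromatic furan and the methyl enol ether of a benzofuran-3(2H)-one. C6 carries a free hydroxyl and the neighbouring C5 a 3-methylbut-2-enyl (prenyl) chain; C4 and C7 are unsubstituted. The target has no stereocentre; C2 and C3 pass through an sp3 stage during ring formation, and both centres are erased on aromatisation. The sensitive groups are the ortho-prenylphenol at C5/C6 (acid closes it onto the alkene), the trisubstituted alkene (no hydrogenolysis, no electrophilic oxidants), the acid-labile 3-methoxyfuran and the electron-rich, easily oxidised core. The difficulty is to put oxygen on C3 of the furan and to methylate two of four oxygen atoms (O on C3 and O on C4') while the other two (O on C6 and O on C3') stay free. The strategy rests on C2: it is bonded to O1, to C3 and to C1' of ring C, while C3 carries oxygen and sits on C3a. C3 can therefore be the formyl carbon of a salicylaldehyde whose phenol oxygen is O1, and C2 can be a benzylic carbon that acts first as a nucleophile (ylide carbon) and then as an electrophile (carbon bearing the sulfonium leaving group).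

## Retrosynthetic reasoning

**16 to 15.** The last operation is cleavage of the two aryl O–Si bonds of 15. Silyl ethers are chosen for O6 and O3' because they come off under neutral, non-reductive conditions. Acetal protection would need acid next to the ortho-prenylphenol and the enol ether, and benzyl ethers would need hydrogenolysis in the presence of the alkene.

**15 to 14.** The O–CH3 bond on C3 is cut. The aromatic furan 15 is the enol ether of ketone 14, so the methyl group is placed on the enolate oxygen while both phenols are still masked and the enol is the only acidic site. The forward reaction has to alkylate an ambident enolate on oxygen; the gain of furan aromaticity and a hard methylating agent favour that.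

**14 to 13.** This is a change of oxidation level only: the C3 ketone comes from the secondary alcohol of 13. What is gained is a precursor with sp3 carbons at C2 and C3, which can be assembled by polar bond formation under mild base.

**13 to 4 and 10, through 11 and 12.** The bonds C2–C3 and O1–C2 are cut, both at C2. This splits the molecule into ring A with all of its substituents (salicylaldehyde 4) and ring C with the C2 carbon (sulfonium salt 10). A cut at C3–C3a would need an acylation or arylation on ring A with its own regiochemical question, and a cut at O1–C7a would need an extra halogen on ring A. In the forward direction ylide 11 must add to the aldehyde carbon to give betaine 12, and oxygen must then displace dimethyl sulfide 9 from the same benzylic carbon.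

**4 to 2 and 3, and 2 to 1.** The bond between C5 of ring A and the prenyl CH2 is cut, to be formed by a palladium-catalysed coupling of bromide 2 with stannane 3. The bromine of 1 fixes the position, which direct C-prenylation of a dihydroxybenzaldehyde would not do. The prenyl group is attached before the annulation so that no palladium chemistry is needed on the oxidation-prone later intermediates. Compound 2 comes from 1 by silylation of the 4-hydroxyl alone; the 2-hydroxyl must stay free because it becomes O1.

**10 to 8 and 9, and 8 to 5.** The C–S bond is cut: 10 is the alkylation product of dimethyl sulfide 9 with benzylic bromide 8. Bromide 8 comes through alcohol 7 and aldehyde 6 from isovanillin 5, which already carries the methyl group on the correct oxygen of ring C, so no selective methylation is needed there.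

## Alternatives that were turned down

**Alternative 1:** Ring A is built de novo by cutting C4–C5 and C6–C7.
- Key step: pyrone ester A2, which carries the benzylic ether of ring C on its C4 and the ester on its C5, is heated with silyl ynol ether A3. The [4+2] adduct loses its lactone bridge and aromatises to benzoate A1.
- For: the polarities match. The nucleophilic β-carbon of A3, which bears the prenyl CH2, meets C6 of the pyrone, and the silyloxy carbon meets C3, so all four substituents of ring A should land correctly in one step. On regiocontrol of ring A this is at least as strong as the chosen route.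
- Against: A1 still lacks ring B. C2–C3 would have to be made afterwards by deprotonating the benzylic ether CH2 and closing onto the ester, in competition with [1,2]-Wittig rearrangement. A2 and A3 each need several steps. The 4-alkoxy group makes the pyrone less electron-poor, so the cycloaddition needs heat at which a silyl ynol ether tends to rearrange by silyl shift and to dimerise.
- Comparison: the chosen strategy buys ring A as a simple arene, needs two steps to prepare it, and forms both new bonds of ring B in one operation. It is much shorter overall.

**Alternative 2:** Both bonds from ring B to ring A, C3–C3a and O1–C7a, are cut.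
- Key step: α-methoxy ketone A5 and dihaloarene A6 are joined with a palladium catalyst, a wide-bite-angle bisphosphine and a carbonate base. α-Arylation at the C–I bond is followed by O-arylation of the enolate at the C–Br bond, giving the bis(methoxymethyl) ether A4 directly.
- For: this is the most direct entry. The furan is formed aromatic with the C3 methoxy group already in place, with no stereocentre and no redox adjustment. After its key step only a deprotection remains, against three steps in the chosen route, so it is stronger on that point.
- Against: A6 needs bromine, iodine, a protected hydroxyl and the prenyl chain placed regiospecifically on one benzene ring, which costs several steps with their own selectivity questions. The enolate of an α-alkoxy ketone is a hindered, chelating partner for α-arylation. The second event needs C–O reductive elimination from a fully substituted enolate at the less reactive C–Br bond, with hydrodehalogenation and diarylation as competitors. The acetal groups must finally be removed with acid beside the ortho-prenylphenol and the enol ether.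
- Comparison: the chosen strategy offers a purchasable ring A precursor, a metal-free ring closure that tolerates the prenyl group, and a final deprotection with fluoride.

**Alternative 3:** C3–C3a is cut, to be formed by acylation of ring A para to the C6 oxygen.
- Key step: acid A8 is converted in situ into its acid chloride and cyclised with a strong Lewis acid to bromo ketone A7.
- For: the benzofuran-3(2H)-one oxidation level is reached directly, so the alcohol oxidation of the chosen route is saved; on this point it is stronger. The C6 oxygen directs para, and the other ortho position lies between two oxygens and is hindered, so the regiochemistry is sound.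
- Against: a strong Lewis acid and HCl are used with two aryl silyl ethers in place. An α-aryl-α-aryloxyacetyl chloride with an electron-rich aryl group is prone to decarbonylation to a stabilised benzylic cation instead of acylation. The prenyl group cannot be present under these conditions, so it must be coupled later onto A7, whose C2–H is acidic and easily oxidised. A8 itself needs several steps.
- Comparison: the chosen strategy pays one extra oxidation, but it runs under mild base with the prenyl group already on ring A and is shorter overall.

Key step: step 7

Remark on the chemistry: 5-bromo-2,4-dihydroxybenzaldehyde 1 and stannane 3 are taken as purchasable. Compound 13 is formed as a racemate and one enantiomer is drawn.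

## Route

Step 1
Reactants: 1 5-bromo-2,4-dihydroxybenzaldehyde
Product: 2 5-bromo-2-hydroxy-4-(triisopropylsilyloxy)benzaldehyde
Conditions: TIPSCl (1.05 equiv), imidazole (2.2 equiv), CH2Cl2, 0 °C → rt
Reagents that add atoms: triisopropylsilyl chloride, CC(C)[Si](Cl)(C(C)C)C(C)C
Why: Selective phenol silylation; the 2-hydroxyl is held in a hydrogen bond to the formyl group, while the 4-hydroxyl (para to CHO, ortho to Br) is free and more acidic, so one equivalent of the bulky chloride should react at O4 only.

Step 2
Reactants: 2 5-bromo-2-hydroxy-4-(triisopropylsilyloxy)benzaldehyde; 3 tributyl(3-methylbut-2-en-1-yl)stannane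
Product: 4 2-hydroxy-5-(3-methylbut-2-en-1-yl)-4-(triisopropylsilyloxy)benzaldehyde
Conditions: 3 (1.3 equiv), Pd(PPh3)4 (5 mol %), DMF, 95 °C, degassed
Reagents that add atoms: none
Why: Stille coupling; zerovalent palladium inserts into the C5–Br bond, the allylic stannane transmetalates, and reductive elimination at the less hindered primary terminus should give the linear prenyl arene. The aldehyde, the free phenol and the silyl ether are tolerated under these neutral conditions.

Step 3
Reactants: 5 isovanillin (3-hydroxy-4-methoxybenzaldehyde)
Product: 6 4-methoxy-3-(triisopropylsilyloxy)benzaldehyde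
Conditions: TIPSCl (1.1 equiv), imidazole (2.2 equiv), DMF, rt
Reagents that add atoms: triisopropylsilyl chloride, CC(C)[Si](Cl)(C(C)C)C(C)C
Why: Standard silylation of the only hydroxyl group; the group matches that on ring A so that both come off together in the last step.

Step 4
Reactants: 6 4-methoxy-3-(triisopropylsilyloxy)benzaldehyde
Product: 7 [4-methoxy-3-(triisopropylsilyloxy)phenyl]methanol
Conditions: NaBH4, MeOH, 0 °C
Reagents that add atoms: none
Why: Hydride reduction of an aryl aldehyde; the hindered aryl silyl ether survives brief exposure to cold methanolic borohydride.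

Step 5
Reactants: 7 [4-methoxy-3-(triisopropylsilyloxy)phenyl]methanol
Product: 8 4-(bromomethyl)-1-methoxy-2-(triisopropylsilyloxy)benzene
Conditions: CBr4 (1.2 equiv), PPh3 (1.2 equiv), CH2Cl2, 0 °C; short silica plug, used at once
Reagents that add atoms: tetrabromomethane, BrC(Br)(Br)Br
Why: Appel bromination under neutral conditions; the alkoxyphosphonium ion is displaced by bromide at a primary benzylic carbon, with no strong acid that could touch the silyl ether or ionise the electron-rich benzylic bromide.

Step 6
Reactants: 8 4-(bromomethyl)-1-methoxy-2-(triisopropylsilyloxy)benzene; 9 dimethyl sulfide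
Product: 10 {[4-methoxy-3-(triisopropylsilyloxy)phenyl]methyl}dimethylsulfonium bromide
Conditions: Me2S (5 equiv), acetone, rt, dark; filter, wash with Et2O, use fresh
Reagents that add atoms: none
Why: SN2 alkylation of a sulfide by an activated benzylic bromide; excess sulfide and precipitation of the salt from acetone should pull the reversible alkylation to the product side.

Step 7
Reactants: 4 2-hydroxy-5-(3-methylbut-2-en-1-yl)-4-(triisopropylsilyloxy)benzaldehyde; 10 {[4-methoxy-3-(triisopropylsilyloxy)phenyl]methyl}dimethylsulfonium bromide
Product: 13 trans-2-[4-methoxy-3-(triisopropylsilyloxy)phenyl]-5-(3-methylbut-2-en-1-yl)-6-(triisopropylsilyloxy)-2,3-dihydro-1-benzofuran-3-ol (racemic), via sulfonium ylide 11 (not isolated), via lithium betaine 12 (not isolated)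
Conditions: 10 (1.3 equiv), LiN(SiMe3)2 (1.3 equiv), THF, −78 °C; then 4 premixed with LiN(SiMe3)2 (1.05 equiv) in THF; −78 °C → rt; H2O quench, non-acidic work-up
Reagents that add atoms: none
Why: LiN(SiMe3)2 converts 10 into the aryl-stabilised ylide 11, whose carbon adds to the formyl group of the lithium phenolate of 4 and gives betaine 12 with the new C2–C3 bond. Oxygen then expels dimethyl sulfide from the benzylic carbon and makes O1–C2: either the phenolate attacks directly (5-exo-tet), or the neighbouring alkoxide first closes an oxirane (3-exo-tet) that the phenolate opens at the same carbon, an endo-type opening made easy by the cation-stabilising para-methoxyaryl group; both paths end in the same dihydrofuran ring, so oxirane formation is not a dead end. The closest known reaction type is the Corey–Chaykovsky-type annulation of salicylaldehydes with sulfonium and sulfoxonium ylides to 2,3-dihydrobenzofuran-3-ols. C2 and C3 are set only relative to each other: the partly reversible addition of a semistabilised ylide favours the anti betaine, and closure through the trans-oxirane with a second inversion at C2 should give the trans racemate, while any direct displacement in that betaine would give the cis isomer. Neither centre survives steps 8 and 9, so the ratio does not matter. The selectivity that is needed is C–C bond formation at the aldehyde instead of O-benzylation of the phenolate by 10, which is secured by deprotonating 10 completely before the phenolate is added, and transfer of the benzylic rather than a methyl carbon, which the aryl stabilisation of 11 secures. The hindered amide base at low temperature should leave both aryl silyl ethers and the prenyl group untouched.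

Step 8
Reactants: 13 trans-2-[4-methoxy-3-(triisopropylsilyloxy)phenyl]-5-(3-methylbut-2-en-1-yl)-6-(triisopropylsilyloxy)-2,3-dihydro-1-benzofuran-3-ol
Product: 14 2-[4-methoxy-3-(triisopropylsilyloxy)phenyl]-5-(3-methylbut-2-en-1-yl)-6-(triisopropylsilyloxy)-1-benzofuran-3(2H)-one (racemic)
Conditions: Dess–Martin periodinane (1.2 equiv), pyridine (3 equiv), CH2Cl2, 0 °C → rt; used promptly under argon
Reagents that add atoms: none
Why: Dess–Martin oxidation of a secondary benzylic alcohol by ligand exchange at iodine and loss of the carbinol hydrogen; the pyridine buffer prevents acid-induced dehydration of 13, and the alkene and silyl ethers are inert to the periodinane. The C3 stereocentre is erased here.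

Step 9
Reactants: 14 2-[4-methoxy-3-(triisopropylsilyloxy)phenyl]-5-(3-methylbut-2-en-1-yl)-6-(triisopropylsilyloxy)-1-benzofuran-3(2H)-one
Product: 15 3-methoxy-2-[4-methoxy-3-(triisopropylsilyloxy)phenyl]-5-(3-methylbut-2-en-1-yl)-6-(triisopropylsilyloxy)-1-benzofuran
Conditions: Me2SO4 (1.5 equiv), K2CO3 (2 equiv), dry degassed acetone, rt, argon
Reagents that add atoms: dimethyl sulfate, COS(=O)(=O)OC
Why: O-Alkylation of an ambident enolate; the C2–H of 14 is acidified by the ketone, the ring oxygen and the aryl group, and the hard sulfate electrophile should react at oxygen because this makes the aromatic furan, whereas C-methylation would build a quaternary centre without that gain. The C2 stereocentre is erased here.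

Step 10
Reactants: 15 3-methoxy-2-[4-methoxy-3-(triisopropylsilyloxy)phenyl]-5-(3-methylbut-2-en-1-yl)-6-(triisopropylsilyloxy)-1-benzofuran
Product: 16 2-(3-hydroxy-4-methoxyphenyl)-3-methoxy-5-(3-methylbut-2-en-1-yl)-1-benzofuran-6-ol (target)
Conditions: Bu4NF (2.4 equiv), AcOH (2.4 equiv), THF, 0 °C, argon
Reagents that add atoms: none
Why: Fluoride-driven cleavage of aryl silyl ethers through pentacoordinate silicon; buffering with acetic acid keeps the liberated electron-rich phenols protonated and away from air oxidation, and no acid strong enough to close the ortho-prenylphenol or hydrolyse the enol ether is present.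

## Compound list

1 | 5-bromo-2,4-dihydroxybenzaldehyde | O=Cc1cc(Br)c(O)cc1O | starting material
2 | 5-bromo-2-hydroxy-4-(triisopropylsilyloxy)benzaldehyde | O=Cc1cc(Br)c(O[Si](C(C)C)(C(C)C)C(C)C)cc1O | intermediate
3 | tributyl(3-methylbut-2-en-1-yl)stannane | CCCC[Sn](CCCC)(CCCC)CC=C(C)C | starting material
4 | 2-hydroxy-5-(3-methylbut-2-en-1-yl)-4-(triisopropylsilyloxy)benzaldehyde | O=Cc1cc(CC=C(C)C)c(O[Si](C(C)C)(C(C)C)C(C)C)cc1O | intermediate
5 | isovanillin (3-hydroxy-4-methoxybenzaldehyde) | COc1ccc(C=O)cc1O | starting material
6 | 4-methoxy-3-(triisopropylsilyloxy)benzaldehyde | COc1ccc(C=O)cc1O[Si](C(C)C)(C(C)C)C(C)C | intermediate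
7 | [4-methoxy-3-(triisopropylsilyloxy)phenyl]methanol | COc1ccc(CO)cc1O[Si](C(C)C)(C(C)C)C(C)C | intermediate
8 | 4-(bromomethyl)-1-methoxy-2-(triisopropylsilyloxy)benzene | COc1ccc(CBr)cc1O[Si](C(C)C)(C(C)C)C(C)C | intermediate
9 | dimethyl sulfide | CSC | starting material
10 | {[4-methoxy-3-(triisopropylsilyloxy)phenyl]methyl}dimethylsulfonium bromide | C[S+](C)Cc1ccc(OC)c(O[Si](C(C)C)(C(C)C)C(C)C)c1.[Br-] | intermediate
11 | (dimethylsulfonio)[4-methoxy-3-(triisopropylsilyloxy)phenyl]methanide (sulfonium ylide, not isolated) | C[S+](C)[CH-]c1ccc(OC)c(O[Si](C(C)C)(C(C)C)C(C)C)c1 | intermediate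
12 | lithium 2-{2-(dimethylsulfonio)-2-[4-methoxy-3-(triisopropylsilyloxy)phenyl]-1-oxidoethyl}-4-(3-methylbut-2-en-1-yl)-5-(triisopropylsilyloxy)phenolate (betaine, diastereomer mixture, not isolated) | [Li+].[O-]c1cc(O[Si](C(C)C)(C(C)C)C(C)C)c(CC=C(C)C)cc1C([O-])C([S+](C)C)c1ccc(OC)c(O[Si](C(C)C)(C(C)C)C(C)C)c1 | intermediate
13 | trans-2-[4-methoxy-3-(triisopropylsilyloxy)phenyl]-5-(3-methylbut-2-en-1-yl)-6-(triisopropylsilyloxy)-2,3-dihydro-1-benzofuran-3-ol, racemic, (2S,3R) enantiomer drawn | O[C@H]1[C@H](c3ccc(OC)c(O[Si](C(C)C)(C(C)C)C(C)C)c3)Oc2cc(O[Si](C(C)C)(C(C)C)C(C)C)c(CC=C(C)C)cc21 | intermediate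
14 | 2-[4-methoxy-3-(triisopropylsilyloxy)phenyl]-5-(3-methylbut-2-en-1-yl)-6-(triisopropylsilyloxy)-1-benzofuran-3(2H)-one, racemic | O=C1C(c3ccc(OC)c(O[Si](C(C)C)(C(C)C)C(C)C)c3)Oc2cc(O[Si](C(C)C)(C(C)C)C(C)C)c(CC=C(C)C)cc21 | intermediate
15 | 3-methoxy-2-[4-methoxy-3-(triisopropylsilyloxy)phenyl]-5-(3-methylbut-2-en-1-yl)-6-(triisopropylsilyloxy)-1-benzofuran | COc1ccc(-c2oc3cc(O[Si](C(C)C)(C(C)C)C(C)C)c(CC=C(C)C)cc3c2OC)cc1O[Si](C(C)C)(C(C)C)C(C)C | intermediate
16 | 2-(3-hydroxy-4-methoxyphenyl)-3-methoxy-5-(3-methylbut-2-en-1-yl)-1-benzofuran-6-ol | COc1ccc(-c2oc3cc(O)c(CC=C(C)C)cc3c2OC)cc1O | target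

## Step count and uncertain steps

Total: 10 steps. Longest linear sequence: 8 steps (steps 3 to 10, from isovanillin 5). Steps 1 and 2 form the second branch, which joins at step 7.

**Step 7 (key step).**
- What may go wrong:
  - Slow addition of ylide 11 to the aldehyde. As a lithium phenolate with a para silyloxy group it is a weak electrophile, so on warming the ylide may be lost to Sommelet–Hauser and Stevens rearrangement.
  - O-Benzylation of the phenolate by 10 if 10 is not fully deprotonated.
  - Dehydration of 13 with loss of the C3 oxygen on acidic work-up or on silica.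
- Fallback: it sets out from bromide 8 and bromo aldehyde 2 and returns at 13.
  - Michaelis–Arbuzov reaction of 8 with triethyl phosphite should give diethyl {[4-methoxy-3-(triisopropylsilyloxy)phenyl]methyl}phosphonate F1.
  - Horner–Wadsworth–Emmons olefination of 2 with the anion of F1 (NaH, THF, warming as needed) should give (E)-4-bromo-2-{2-[4-methoxy-3-(triisopropylsilyloxy)phenyl]ethenyl}-5-(triisopropylsilyloxy)phenol F2. The phosphonate anion is thermally stable, so this step can be forced where the sulfonium ylide cannot.
  - Epoxidation of F2 with mCPBA buffered by NaHCO3, while no prenyl alkene is yet present, is followed by spontaneous opening of the oxirane by the ortho phenol at the para-methoxybenzylic carbon. This should give trans-5-bromo-2-[4-methoxy-3-(triisopropylsilyloxy)phenyl]-6-(triisopropylsilyloxy)-2,3-dihydro-1-benzofuran-3-ol F3.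
  - Stille coupling of F3 with stannane 3 under the conditions of step 2 then gives 13.

**Step 2.**
- What may go wrong:
  - Transfer of the prenyl group through its tertiary terminus, giving the branched isomer.
  - Slow oxidative addition into an electron-rich bromide flanked by a bulky silyl ether.
  - Protodestannylation of 3 by the free phenol.
- Fallback: it sets out from 2 and returns at 4.
  - Stille coupling with allyltributylstannane, which has no regiochemical ambiguity, should give 2-hydroxy-5-(prop-2-en-1-yl)-4-(triisopropylsilyloxy)benzaldehyde F4.
  - Cross-metathesis of F4 with excess 2-methylbut-2-ene and the second-generation Grubbs catalyst converts the allyl group into the prenyl group of 4.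

**Step 9.**
- What may go wrong:
  - C-Methylation at C2.
  - Autoxidation of the enolate at C2 by traces of air.
  - Carbonate-induced loss of a silyl group followed by methylation of the freed phenol.
- Fallback: it sets out from 14 and returns at 15, and it avoids base and enolate altogether.
  - Trimethyl orthoformate in methanol with catalytic toluenesulfonic acid should convert 14 into 3,3-dimethoxy-2-[4-methoxy-3-(triisopropylsilyloxy)phenyl]-5-(3-methylbut-2-en-1-yl)-6-(triisopropylsilyloxy)-2,3-dihydro-1-benzofuran F5.
  - F5 loses methanol under the same conditions to give the aromatic enol ether 15. With both phenols silylated, the prenyl group cannot cyclise under this mild acid.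

**Step 8.**
- What may go wrong:
  - Further oxidation at the doubly activated C2–H of the product ketone.
  - Acid-promoted dehydration of 13 before it is oxidised.
- Fallback: it sets out from 13 and returns at 15, bypassing 14.
  - O-Methylation of the C3 alkoxide (NaH, MeI, THF, 0 °C) should give trans-3-methoxy-2-[4-methoxy-3-(triisopropylsilyloxy)phenyl]-5-(3-methylbut-2-en-1-yl)-6-(triisopropylsilyloxy)-2,3-dihydro-1-benzofuran F6.
  - Dehydrogenation of F6 with DDQ in dioxane aromatises ring B to 15 by hydride abstraction at the benzylic, oxygen-bearing C2 and loss of the C3 proton. Oxidation at the benzylic-allylic CH2 of the prenyl group is the risk of this fallback.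

## Further compounds

F1 | step 7 | diethyl {[4-methoxy-3-(triisopropylsilyloxy)phenyl]methyl}phosphonate | CCOP(=O)(OCC)Cc1ccc(OC)c(O[Si](C(C)C)(C(C)C)C(C)C)c1
F2 | step 7 | (E)-4-bromo-2-{2-[4-methoxy-3-(triisopropylsilyloxy)phenyl]ethenyl}-5-(triisopropylsilyloxy)phenol | Oc1cc(O[Si](C(C)C)(C(C)C)C(C)C)c(Br)cc1/C=C/c1ccc(OC)c(O[Si](C(C)C)(C(C)C)C(C)C)c1
F3 | step 7 | trans-5-bromo-2-[4-methoxy-3-(triisopropylsilyloxy)phenyl]-6-(triisopropylsilyloxy)-2,3-dihydro-1-benzofuran-3-ol, racemic, (2S,3R) enantiomer drawn | O[C@H]1[C@H](c3ccc(OC)c(O[Si](C(C)C)(C(C)C)C(C)C)c3)Oc2cc(O[Si](C(C)C)(C(C)C)C(C)C)c(Br)cc21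
F4 | step 2 | 2-hydroxy-5-(prop-2-en-1-yl)-4-(triisopropylsilyloxy)benzaldehyde | O=Cc1cc(CC=C)c(O[Si](C(C)C)(C(C)C)C(C)C)cc1O
F5 | step 9 | 3,3-dimethoxy-2-[4-methoxy-3-(triisopropylsilyloxy)phenyl]-5-(3-methylbut-2-en-1-yl)-6-(triisopropylsilyloxy)-2,3-dihydro-1-benzofuran, racemic | COC1(OC)C(c2ccc(OC)c(O[Si](C(C)C)(C(C)C)C(C)C)c2)Oc2cc(O[Si](C(C)C)(C(C)C)C(C)C)c(CC=C(C)C)cc12
F6 | step 8 | trans-3-methoxy-2-[4-methoxy-3-(triisopropylsilyloxy)phenyl]-5-(3-methylbut-2-en-1-yl)-6-(triisopropylsilyloxy)-2,3-dihydro-1-benzofuran, racemic, (2S,3R) enantiomer drawn | CO[C@H]1[C@H](c3ccc(OC)c(O[Si](C(C)C)(C(C)C)C(C)C)c3)Oc2cc(O[Si](C(C)C)(C(C)C)C(C)C)c(CC=C(C)C)cc21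
A1 | alternative 1 | methyl 2-{[4-methoxy-3-(triisopropylsilyloxy)phenyl]methoxy}-5-(3-methylbut-2-en-1-yl)-4-(triisopropylsilyloxy)benzoate | COC(=O)c1cc(CC=C(C)C)c(O[Si](C(C)C)(C(C)C)C(C)C)cc1OCc1ccc(OC)c(O[Si](C(C)C)(C(C)C)C(C)C)c1
A2 | alternative 1 | methyl 4-{[4-methoxy-3-(triisopropylsilyloxy)phenyl]methoxy}-2-oxo-2H-pyran-5-carboxylate | COC(=O)C1=COC(=O)C=C1OCc1ccc(OC)c(O[Si](C(C)C)(C(C)C)C(C)C)c1
A3 | alternative 1 | triisopropyl[(5-methylhex-4-en-1-yn-1-yl)oxy]silane | CC(C)=CCC#CO[Si](C(C)C)(C(C)C)C(C)C
A4 | alternative 2 | 3-methoxy-2-[4-methoxy-3-(methoxymethoxy)phenyl]-6-(methoxymethoxy)-5-(3-methylbut-2-en-1-yl)-1-benzofuran | COCOc1cc2oc(-c3ccc(OC)c(OCOC)c3)c(OC)c2cc1CC=C(C)C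
A5 | alternative 2 | 2-methoxy-1-[4-methoxy-3-(methoxymethoxy)phenyl]ethan-1-one | COCC(=O)c1ccc(OC)c(OCOC)c1
A6 | alternative 2 | 1-bromo-2-iodo-5-(methoxymethoxy)-4-(3-methylbut-2-en-1-yl)benzene | COCOc1cc(Br)c(I)cc1CC=C(C)C
A7 | alternative 3 | 5-bromo-2-[4-methoxy-3-(triisopropylsilyloxy)phenyl]-6-(triisopropylsilyloxy)-1-benzofuran-3(2H)-one, racemic | O=C1c2cc(Br)c(O[Si](C(C)C)(C(C)C)C(C)C)cc2OC1c1ccc(OC)c(O[Si](C(C)C)(C(C)C)C(C)C)c1
A8 | alternative 3 | 2-[4-bromo-3-(triisopropylsilyloxy)phenoxy]-2-[4-methoxy-3-(triisopropylsilyloxy)phenyl]acetic acid, racemic | OC(=O)C(Oc1ccc(Br)c(O[Si](C(C)C)(C(C)C)C(C)C)c1)c1ccc(OC)c(O[Si](C(C)C)(C(C)C)C(C)C)c1
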